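**Retrosynthetic overview**

1. The target comes from a pentabenzyl ether acetonide by acetal hydrolysis and hydrogenolysis. Its two diol carbons are the carbinol carbons of D-tartaric acid, with each carboxyl group exchanged for an aryl group by a trans-selective decarboxylative arylation on the acetonide.
2. The ring A partner is a (2S,3S)-4-bromo-2,3-dihydrobenzofuran, made from a 3-aryl lactol and an aryl Grignard reagent; acid ring closure puts C2 trans to C3.
3. The lactol comes from oxidative cleavage of an o-(1-arylbut-2-enyl)phenol. That phenol is made by an aromatic Claisen rearrangement ([3,3]) of an aryl 1-methyl-3-arylallyl ether, which forms the C3a–C3 bond and moves the chirality of the lactate-derived C–O centre onto C3.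
4. The ether comes from a Mitsunobu reaction of 3-(benzyloxy)-5-bromophenol with methyl (R)-lactate, then ester reduction and Horner–Wadsworth–Emmons olefination.
5. Ring order: all benzene rings and the dioxolane are bought. The only ring built is the dihydrofuran ring, first as a lactol (step 9), then in final form (step 10).

Assumption: compounds 1, 3, 6, 8, 10 and 16 (the last as its THF solution) are taken as catalogue items; dtbbpy = 4,4′-di-tert-butyl-2,2′-bipyridine, dme = 1,2-dimethoxyethane.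

**Route**

Step 1
Reactants: 1 dimethyl (4S,5S)-2,2-dimethyl-1,3-dioxolane-4,5-dicarboxylate (dimethyl 2,3-O-isopropylidene-D-tartrate)
Product: 2 (4S,5S)-5-(methoxycarbonyl)-2,2-dimethyl-1,3-dioxolane-4-carboxylic acid
Conditions: KOH (1.0 equiv), MeOH, 0 °C → rt; then 1 M HCl, 0 °C, pH 3
Reagents that add atoms: potassium hydroxide, [K+].[OH-]
Why: Mono-saponification of a C2-symmetric diester, whose two ester groups are homotopic so only one half-ester can form and its carboxylate slows the second hydrolysis; both stereocentres are those bought with D-tartaric acid and are untouched.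

Step 2
Reactants: 2 (4S,5S)-5-(methoxycarbonyl)-2,2-dimethyl-1,3-dioxolane-4-carboxylic acid; 3 1-(benzyloxy)-4-iodobenzene
Product: 4 methyl (4S,5R)-5-[4-(benzyloxy)phenyl]-2,2-dimethyl-1,3-dioxolane-4-carboxylate
Conditions: Ir[dF(CF3)ppy]2(dtbbpy)PF6 (1 mol %), NiCl2·dme (10 mol %), dtbbpy (15 mol %), Cs2CO3, DMF, blue LEDs, rt
Reagents that add atoms: none
Why: Photoredox/nickel decarboxylative arylation of an α-alkoxy acid, in which the dioxolan-4-yl radical is captured by the aryl–nickel species on the face away from the neighbouring CO2Me group, so the new C–aryl centre is set trans by the bought tartrate centre.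

Step 3
Reactants: 4 methyl (4S,5R)-5-[4-(benzyloxy)phenyl]-2,2-dimethyl-1,3-dioxolane-4-carboxylate
Product: 5 (4S,5R)-5-[4-(benzyloxy)phenyl]-2,2-dimethyl-1,3-dioxolane-4-carboxylic acid
Conditions: LiOH·H2O, THF/H2O (3:1), 0 °C; then 1 M HCl, 0 °C, pH 3
Reagents that add atoms: lithium hydroxide, [Li+].[OH-]
Why: Ester saponification; the aryl-bearing centre cannot epimerise under base, and epimerisation at C4 is harmless because trans is the stable isomer and C4 is re-made in step 11.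

Step 4
Reactants: 6 5-bromobenzene-1,3-diol
Product: 7 3-(benzyloxy)-5-bromophenol
Conditions: BnBr (1.0 equiv), K2CO3, acetone, reflux
Reagents that add atoms: benzyl bromide, BrCc1ccccc1
Why: Williamson ether synthesis on a symmetric diol, giving the mono-ether statistically (about half, with diol and bis-ether separated and the diol recycled).

Step 5
Reactants: 7 3-(benzyloxy)-5-bromophenol; 8 methyl (2R)-2-hydroxypropanoate (methyl D-lactate)
Product: 9 methyl (2S)-2-[3-(benzyloxy)-5-bromophenoxy]propanoate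
Conditions: PPh3, DIAD, THF, 0 °C → rt
Reagents that add atoms: none
Why: Mitsunobu etherification of an α-hydroxy ester with a phenol proceeds by clean SN2 inversion, turning the bought (R) centre into the (S) aryl ether.

Step 6
Reactants: 10 1,3-bis(benzyloxy)-5-(bromomethyl)benzene
Product: 11 diethyl {[3,5-bis(benzyloxy)phenyl]methyl}phosphonate
Conditions: P(OEt)3 (neat), 140 °C
Reagents that add atoms: triethyl phosphite, CCOP(OCC)OCC
Why: Michaelis–Arbuzov reaction of a primary benzylic bromide, driven by loss of volatile bromoethane.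

Step 7
Reactants: 9 methyl (2S)-2-[3-(benzyloxy)-5-bromophenoxy]propanoate; 11 diethyl {[3,5-bis(benzyloxy)phenyl]methyl}phosphonate
Product: 13 1-(benzyloxy)-3-bromo-5-{[(2S,3E)-4-[3,5-bis(benzyloxy)phenyl]but-3-en-2-yl]oxy}benzene, via aldehyde 12 (not isolated)
Conditions: i-Bu2AlH, CH2Cl2, −78 °C, aq potassium sodium tartrate work-up; crude 12 added to 11/NaN(SiMe3)2, THF, −78 °C → rt
Reagents that add atoms: none
Why: Partial ester reduction (the aluminate is stable at −78 °C) then Horner–Wadsworth–Emmons olefination with a benzylic phosphonate gives the E-styrene; the α-aryloxy centre is not touched as long as the aldehyde is used cold and at once.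

Step 8
Reactants: 13 1-(benzyloxy)-3-bromo-5-{[(2S,3E)-4-[3,5-bis(benzyloxy)phenyl]but-3-en-2-yl]oxy}benzene
Product: 14 5-(benzyloxy)-2-[(1S,2E)-1-[3,5-bis(benzyloxy)phenyl]but-2-en-1-yl]-3-bromophenol
Conditions: PhNEt2, 185 °C, argon, sealed tube
Reagents that add atoms: none
Why: Aromatic Claisen rearrangement ([3,3]-sigmatropic) through a chair transition state with the methyl group equatorial delivers the aryl carbon to the alkene face that carried the C–O bond, so the (S) C–O centre becomes the (S) diarylmethine (future C3); the meta-bromine directs migration toward itself and the meta-benzyloxy group directs it away from itself, both favouring the carbon next to bromine.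

Step 9
Reactants: 14 5-(benzyloxy)-2-[(1S,2E)-1-[3,5-bis(benzyloxy)phenyl]but-2-en-1-yl]-3-bromophenol
Product: 15 (3S)-6-(benzyloxy)-3-[3,5-bis(benzyloxy)phenyl]-4-bromo-2,3-dihydro-1-benzofuran-2-ol
Conditions: OsO4 (2 mol %), NaIO4 (4 equiv), 2,6-lutidine, 1,4-dioxane/H2O (3:1), rt
Reagents that add atoms: sodium periodate, [Na+].[O-]I(=O)(=O)=O; osmium tetroxide (catalytic oxygen carrier), O=[Os](=O)(=O)=O
Why: Lemieux–Johnson cleavage of the disubstituted alkene gives the diarylacetaldehyde, which is trapped at once by the ortho phenol as the lactol (both C2 anomers), keeping the enolisable C3 centre out of the free aldehyde form.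

Step 10
Reactants: 15 (3S)-6-(benzyloxy)-3-[3,5-bis(benzyloxy)phenyl]-4-bromo-2,3-dihydro-1-benzofuran-2-ol; 16 [4-(benzyloxy)phenyl]magnesium bromide
Product: 18 (2S,3S)-6-(benzyloxy)-2-[4-(benzyloxy)phenyl]-3-[3,5-bis(benzyloxy)phenyl]-4-bromo-2,3-dihydro-1-benzofuran, via diol 17 (not isolated)
Conditions: 16 (3 equiv), LaCl3·2LiCl (30 mol %), THF, −78 → 0 °C; aq NH4Cl; then p-TsOH·H2O (10 mol %), CH2Cl2, 0 °C
Reagents that add atoms: none
Why: Lanthanum-assisted Grignard addition to the ring-opened lactol (addition favoured over enolisation) gives the carbinol mixture, and acid-catalysed cyclodehydration through the 4-benzyloxybenzyl cation closes the ring with the C2 aryl anti to the C3 aryl, so C2 is set trans by C3 (the ring closure is reversible and trans is also the stable isomer).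

Step 11
Reactants: 18 (2S,3S)-6-(benzyloxy)-2-[4-(benzyloxy)phenyl]-3-[3,5-bis(benzyloxy)phenyl]-4-bromo-2,3-dihydro-1-benzofuran; 5 (4S,5R)-5-[4-(benzyloxy)phenyl]-2,2-dimethyl-1,3-dioxolane-4-carboxylic acid
Product: 19 (2S,3S)-6-(benzyloxy)-2-[4-(benzyloxy)phenyl]-4-{(4R,5R)-5-[4-(benzyloxy)phenyl]-2,2-dimethyl-1,3-dioxolan-4-yl}-3-[3,5-bis(benzyloxy)phenyl]-2,3-dihydro-1-benzofuran
Conditions: 5 (2 equiv), Ir[dF(CF3)ppy]2(dtbbpy)PF6 (2 mol %), NiCl2·dme (15 mol %), dtbbpy (20 mol %), Cs2CO3, DMF, blue LEDs, rt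
Reagents that add atoms: none
Why: Second photoredox/nickel decarboxylative arylation, in which the planar dioxolanyl radical from 5 couples with the aryl bromide anti to the neighbouring aryl group, so the second diol carbon is set trans by the first and the acetonide carries the (R,R) arrangement derived from D-tartrate.

Step 12
Reactants: 19 (2S,3S)-6-(benzyloxy)-2-[4-(benzyloxy)phenyl]-4-{(4R,5R)-5-[4-(benzyloxy)phenyl]-2,2-dimethyl-1,3-dioxolan-4-yl}-3-[3,5-bis(benzyloxy)phenyl]-2,3-dihydro-1-benzofuran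
Product: 20 (1R,2R)-1-{(2S,3S)-6-(benzyloxy)-2-[4-(benzyloxy)phenyl]-3-[3,5-bis(benzyloxy)phenyl]-2,3-dihydro-1-benzofuran-4-yl}-2-[4-(benzyloxy)phenyl]ethane-1,2-diol
Conditions: AcOH/H2O/THF (4:1:1), 50 °C
Reagents that add atoms: none
Why: Mild acetal hydrolysis cleaves at the ketal carbon and not at the benzylic C–O bonds; it is done before debenzylation because O-benzylated rings stabilise benzylic cations far less than free para-phenols, so no stereocentre is touched.

Step 13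
Reactants: 20 (1R,2R)-1-{(2S,3S)-6-(benzyloxy)-2-[4-(benzyloxy)phenyl]-3-[3,5-bis(benzyloxy)phenyl]-2,3-dihydro-1-benzofuran-4-yl}-2-[4-(benzyloxy)phenyl]ethane-1,2-diol
Product: 21 (1R,2R)-1-[(2S,3S)-3-(3,5-dihydroxyphenyl)-6-hydroxy-2-(4-hydroxyphenyl)-2,3-dihydro-1-benzofuran-4-yl]-2-(4-hydroxyphenyl)ethane-1,2-diol (CNP0105259.1)
Conditions: H2 (1 atm), 10% Pd/C, EtOAc/MeOH (1:1), rt
Reagents that add atoms: none
Why: Hydrogenolysis of the five aryl benzyl ethers under neutral conditions is much faster than cleavage of the free secondary benzylic alcohols or of the cyclic benzylic aryl ether, and the molecule has no alkene or halogen left to reduce.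

**Compound list**

1 | dimethyl (4S,5S)-2,2-dimethyl-1,3-dioxolane-4,5-dicarboxylate | COC(=O)[C@H]1OC(C)(C)O[C@@H]1C(=O)OC | starting material
2 | (4S,5S)-5-(methoxycarbonyl)-2,2-dimethyl-1,3-dioxolane-4-carboxylic acid | OC(=O)[C@H]1OC(C)(C)O[C@@H]1C(=O)OC | intermediate
3 | 1-(benzyloxy)-4-iodobenzene | Ic1ccc(OCc2ccccc2)cc1 | starting material
4 | methyl (4S,5R)-5-[4-(benzyloxy)phenyl]-2,2-dimethyl-1,3-dioxolane-4-carboxylate | c1ccccc1COc1ccc(cc1)[C@H]1OC(C)(C)O[C@@H]1C(=O)OC | intermediate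
5 | (4S,5R)-5-[4-(benzyloxy)phenyl]-2,2-dimethyl-1,3-dioxolane-4-carboxylic acid | c1ccccc1COc1ccc(cc1)[C@H]1OC(C)(C)O[C@@H]1C(O)=O | intermediate
6 | 5-bromobenzene-1,3-diol | Oc1cc(O)cc(Br)c1 | starting material
7 | 3-(benzyloxy)-5-bromophenol | Oc1cc(Br)cc(OCc2ccccc2)c1 | intermediate
8 | methyl (2R)-2-hydroxypropanoate | C[C@@H](O)C(=O)OC | starting material
9 | methyl (2S)-2-[3-(benzyloxy)-5-bromophenoxy]propanoate | C[C@H](Oc1cc(Br)cc(OCc2ccccc2)c1)C(=O)OC | intermediate
10 | 1,3-bis(benzyloxy)-5-(bromomethyl)benzene | BrCc1cc(OCc2ccccc2)cc(OCc2ccccc2)c1 | starting material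
11 | diethyl {[3,5-bis(benzyloxy)phenyl]methyl}phosphonate | CCOP(=O)(Cc1cc(OCc2ccccc2)cc(OCc2ccccc2)c1)OCC | intermediate
12 | (2S)-2-[3-(benzyloxy)-5-bromophenoxy]propanal | C[C@H](Oc1cc(Br)cc(OCc2ccccc2)c1)C=O | intermediate
13 | 1-(benzyloxy)-3-bromo-5-{[(2S,3E)-4-[3,5-bis(benzyloxy)phenyl]but-3-en-2-yl]oxy}benzene | C[C@H](Oc1cc(Br)cc(OCc2ccccc2)c1)/C=C/c1cc(OCc2ccccc2)cc(OCc2ccccc2)c1 | intermediate
14 | 5-(benzyloxy)-2-[(1S,2E)-1-[3,5-bis(benzyloxy)phenyl]but-2-en-1-yl]-3-bromophenol | Oc1cc(OCc2ccccc2)cc(Br)c1[C@H](c1cc(OCc2ccccc2)cc(OCc2ccccc2)c1)/C=C/C | intermediate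
15 | (3S)-6-(benzyloxy)-3-[3,5-bis(benzyloxy)phenyl]-4-bromo-2,3-dihydro-1-benzofuran-2-ol | OC1Oc2cc(OCc3ccccc3)cc(Br)c2[C@@H]1c1cc(OCc3ccccc3)cc(OCc3ccccc3)c1 | intermediate
16 | [4-(benzyloxy)phenyl]magnesium bromide | Br[Mg]c1ccc(OCc2ccccc2)cc1 | starting material
17 | 5-(benzyloxy)-2-[(1S)-1-[3,5-bis(benzyloxy)phenyl]-2-[4-(benzyloxy)phenyl]-2-hydroxyethyl]-3-bromophenol | Oc1cc(OCc2ccccc2)cc(Br)c1[C@H](c1cc(OCc2ccccc2)cc(OCc2ccccc2)c1)C(O)c1ccc(OCc2ccccc2)cc1 | intermediate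
18 | (2S,3S)-6-(benzyloxy)-2-[4-(benzyloxy)phenyl]-3-[3,5-bis(benzyloxy)phenyl]-4-bromo-2,3-dihydro-1-benzofuran | Brc1cc(OCc3ccccc3)cc2c1[C@H](c1cc(OCc3ccccc3)cc(OCc3ccccc3)c1)[C@@H](c1ccc(OCc3ccccc3)cc1)O2 | intermediate
19 | (2S,3S)-6-(benzyloxy)-2-[4-(benzyloxy)phenyl]-4-{(4R,5R)-5-[4-(benzyloxy)phenyl]-2,2-dimethyl-1,3-dioxolan-4-yl}-3-[3,5-bis(benzyloxy)phenyl]-2,3-dihydro-1-benzofuran | c1ccccc1COc1ccc(cc1)[C@H]1OC(C)(C)O[C@@H]1c1cc(OCc3ccccc3)cc2c1[C@H](c1cc(OCc3ccccc3)cc(OCc3ccccc3)c1)[C@@H](c1ccc(OCc3ccccc3)cc1)O2 | intermediate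
20 | (1R,2R)-1-{(2S,3S)-6-(benzyloxy)-2-[4-(benzyloxy)phenyl]-3-[3,5-bis(benzyloxy)phenyl]-2,3-dihydro-1-benzofuran-4-yl}-2-[4-(benzyloxy)phenyl]ethane-1,2-diol | c1ccccc1COc1ccc(cc1)[C@@H](O)[C@H](O)c1cc(OCc3ccccc3)cc2c1[C@H](c1cc(OCc3ccccc3)cc(OCc3ccccc3)c1)[C@@H](c1ccc(OCc3ccccc3)cc1)O2 | intermediate
21 | (1R,2R)-1-[(2S,3S)-3-(3,5-dihydroxyphenyl)-6-hydroxy-2-(4-hydroxyphenyl)-2,3-dihydro-1-benzofuran-4-yl]-2-(4-hydroxyphenyl)ethane-1,2-diol | Oc1ccc([C@@H](O)[C@H](O)c2cc(O)cc3c2[C@H](c2cc(O)cc(O)c2)[C@@H](c2ccc(O)cc2)O3)cc1 | target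

**Step count and risks**

Total step count: 13. Longest linear sequence: 9 steps (steps 4, 5, 7, 8, 9, 10, 11, 12, 13, from 6 to 21).

**Step 8 (Claisen rearrangement).** The main danger is migration to the other ortho carbon, next to the benzyloxy group, made worse by the bulky migrating terminus. A second danger is partial loss of chirality transfer through the chair with axial methyl or through ionisation of the secondary cinnamyl-type ether. Any C3 enantiomer that forms becomes a separable diastereomer at 19.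

The fallback removes the regiochemical question by symmetry. It sets out from 8 and bought 3,5-dibromophenol (Oc1cc(Br)cc(Br)c1), reuses 11 and 16, and comes back at 18:
- Mitsunobu reaction gives methyl (2S)-2-(3,5-dibromophenoxy)propanoate F1.
- i-Bu2AlH gives (2S)-2-(3,5-dibromophenoxy)propanal F2.
- Olefination with 11 gives 1-{[(2S,3E)-4-[3,5-bis(benzyloxy)phenyl]but-3-en-2-yl]oxy}-3,5-dibromobenzene F3.
- Claisen rearrangement, where both ortho carbons are now equivalent and each flanked by bromine, gives 2-[(1S,2E)-1-[3,5-bis(benzyloxy)phenyl]but-2-en-1-yl]-3,5-dibromophenol F4.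
- OsO4/NaIO4 gives (3S)-3-[3,5-bis(benzyloxy)phenyl]-4,6-dibromo-2,3-dihydro-1-benzofuran-2-ol F5.
- Addition of 16 gives 2-[(1S)-1-[3,5-bis(benzyloxy)phenyl]-2-[4-(benzyloxy)phenyl]-2-hydroxyethyl]-3,5-dibromophenol F6, closed with acid to (2S,3S)-2-[4-(benzyloxy)phenyl]-3-[3,5-bis(benzyloxy)phenyl]-4,6-dibromo-2,3-dihydro-1-benzofuran F7.
- Palladium-catalysed C–O coupling of F7 with benzyl alcohol ([(C3H5)PdCl]2, t-BuBrettPhos, Cs2CO3, toluene, 90 °C) at the unhindered C6–Br, leaving the hindered C4–Br, gives 18.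

**Step 10 (Grignard addition and acid closure).** The opened lactol is a doubly benzylic aldehyde that can enolise and lose the C3 configuration under the basic reagent. The acid closure could also give a hydride shift or some cis isomer.

The fallback avoids both the free aldehyde and protic acid. It sets out from 15 and comes back at 18:
- Benzenesulfinic acid and CaCl2 in CH2Cl2 convert 15 into (3S)-2-(benzenesulfonyl)-6-(benzyloxy)-3-[3,5-bis(benzyloxy)phenyl]-4-bromo-2,3-dihydro-1-benzofuran F8.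
- 16 is transmetalated with ZnBr2 to [4-(benzyloxy)phenyl]zinc bromide F9.
- F8 and F9 (THF, rt) react by sulfinate loss and arylzinc addition to the cyclic oxocarbenium ion anti to the C3 aryl group, giving 18 directly.

**Step 11 (second decarboxylative arylation).** The aryl bromide of 18 is ortho-hindered by the ring-fusion carbon carrying C3, which may slow oxidative addition and radical capture at nickel and let protodecarboxylation win.

The fallback inverts the roles of the partners. It sets out from 5 and 18 and comes back at 19: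
- 5 with N-hydroxyphthalimide, DIC and catalytic DMAP gives 1,3-dioxo-1,3-dihydro-2H-isoindol-2-yl (4S,5R)-5-[4-(benzyloxy)phenyl]-2,2-dimethyl-1,3-dioxolane-4-carboxylate F10.
- 18 with n-BuLi (THF, −78 °C) gives {(2S,3S)-6-(benzyloxy)-2-[4-(benzyloxy)phenyl]-3-[3,5-bis(benzyloxy)phenyl]-2,3-dihydro-1-benzofuran-4-yl}lithium F11.
- ZnCl2 converts F11 into {(2S,3S)-6-(benzyloxy)-2-[4-(benzyloxy)phenyl]-3-[3,5-bis(benzyloxy)phenyl]-2,3-dihydro-1-benzofuran-4-yl}zinc chloride F12.
- Nickel-catalysed decarboxylative Negishi coupling of F10 with F12 (NiCl2·dme, dtbbpy, THF/DMF, rt), again trans-selective on the dioxolane, gives 19.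

**Further compounds**

F1 | step 8 | methyl (2S)-2-(3,5-dibromophenoxy)propanoate | C[C@H](Oc1cc(Br)cc(Br)c1)C(=O)OC
F2 | step 8 | (2S)-2-(3,5-dibromophenoxy)propanal | C[C@H](Oc1cc(Br)cc(Br)c1)C=O
F3 | step 8 | 1-{[(2S,3E)-4-[3,5-bis(benzyloxy)phenyl]but-3-en-2-yl]oxy}-3,5-dibromobenzene | C[C@H](Oc1cc(Br)cc(Br)c1)/C=C/c1cc(OCc2ccccc2)cc(OCc2ccccc2)c1
F4 | step 8 | 2-[(1S,2E)-1-[3,5-bis(benzyloxy)phenyl]but-2-en-1-yl]-3,5-dibromophenol | Oc1cc(Br)cc(Br)c1[C@H](c1cc(OCc2ccccc2)cc(OCc2ccccc2)c1)/C=C/C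
F5 | step 8 | (3S)-3-[3,5-bis(benzyloxy)phenyl]-4,6-dibromo-2,3-dihydro-1-benzofuran-2-ol | OC1Oc2cc(Br)cc(Br)c2[C@@H]1c1cc(OCc3ccccc3)cc(OCc3ccccc3)c1
F6 | step 8 | 2-[(1S)-1-[3,5-bis(benzyloxy)phenyl]-2-[4-(benzyloxy)phenyl]-2-hydroxyethyl]-3,5-dibromophenol | Oc1cc(Br)cc(Br)c1[C@H](c1cc(OCc2ccccc2)cc(OCc2ccccc2)c1)C(O)c1ccc(OCc2ccccc2)cc1
F7 | step 8 | (2S,3S)-2-[4-(benzyloxy)phenyl]-3-[3,5-bis(benzyloxy)phenyl]-4,6-dibromo-2,3-dihydro-1-benzofuran | Brc1cc(Br)cc2c1[C@H](c1cc(OCc3ccccc3)cc(OCc3ccccc3)c1)[C@@H](c1ccc(OCc3ccccc3)cc1)O2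
F8 | step 10 | (3S)-2-(benzenesulfonyl)-6-(benzyloxy)-3-[3,5-bis(benzyloxy)phenyl]-4-bromo-2,3-dihydro-1-benzofuran | O=S(=O)(c1ccccc1)C1Oc2cc(OCc3ccccc3)cc(Br)c2[C@@H]1c1cc(OCc3ccccc3)cc(OCc3ccccc3)c1
F9 | step 10 | [4-(benzyloxy)phenyl]zinc bromide | Br[Zn]c1ccc(OCc2ccccc2)cc1
F10 | step 11 | 1,3-dioxo-1,3-dihydro-2H-isoindol-2-yl (4S,5R)-5-[4-(benzyloxy)phenyl]-2,2-dimethyl-1,3-dioxolane-4-carboxylate | c1ccccc1COc1ccc(cc1)[C@H]1OC(C)(C)O[C@@H]1C(=O)ON1C(=O)c2ccccc2C1=O
F11 | step 11 | {(2S,3S)-6-(benzyloxy)-2-[4-(benzyloxy)phenyl]-3-[3,5-bis(benzyloxy)phenyl]-2,3-dihydro-1-benzofuran-4-yl}lithium | [Li]c1cc(OCc3ccccc3)cc2c1[C@H](c1cc(OCc3ccccc3)cc(OCc3ccccc3)c1)[C@@H](c1ccc(OCc3ccccc3)cc1)O2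
F12 | step 11 | {(2S,3S)-6-(benzyloxy)-2-[4-(benzyloxy)phenyl]-3-[3,5-bis(benzyloxy)phenyl]-2,3-dihydro-1-benzofuran-4-yl}zinc chloride | Cl[Zn]c1cc(OCc3ccccc3)cc2c1[C@H](c1cc(OCc3ccccc3)cc(OCc3ccccc3)c1)[C@@H](c1ccc(OCc3ccccc3)cc1)O2
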